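**Retrosynthetic overview**
1. Target ⇒ Yamaguchi esterification of the C3‑OH of a 3β,4α,11‑triol enone with (2S,3R)‑2,3‑dimethyloxirane‑2‑carboxylic acid (from tiglyl alcohol by Sharpless epoxidation and oxidation).
2. Ring B hydroxy‑enone ⇐ singlet‑oxygen ene reaction of a 7(11)‑en‑8‑one ⇐ aldol condensation of the C8 ketone with acetone.
3. Ring A trans‑3β,4α‑diol ⇐ hydroxyl‑directed reduction of a 4α‑hydroxy‑3‑ketone ⇐ reductive α‑hydroxylation of the Δ4‑3‑ketone (sets C4 and C5).
4. Decalin‑3,8‑dione ⇐ one‑carbon ring expansion (1,2‑shift of the quaternary carbon) of the cyclopentanone of a Hajos–Parrish‑type hydrindenedione.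
5. Ring order: ring A first (Michael addition and asymmetric aldol from 2‑methylcyclopentane‑1,3‑dione and ethyl vinyl ketone, setting C10), then ring B by expansion of the five‑membered ring.

Assumption: decalin compounds carry eudesmane numbering (C10 = methyl‑bearing ring‑fusion carbon, C5 = ring‑fusion CH, C3/C4 = oxygenated ring A carbons, C8 = ring B carbonyl, C11 = carbinol carbon); α is the face opposite the C10 methyl.

**Step 1**
Reactants: 1 2‑methylcyclopentane‑1,3‑dione; 2 pent‑1‑en‑3‑one (ethyl vinyl ketone)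
Product: 3 2‑methyl‑2‑(3‑oxopentyl)cyclopentane‑1,3‑dione
Conditions: H2O, AcOH (cat.), 70 °C
Reagents that add atoms: none
Why: Michael addition of the acidic 1,3‑dione to the vinyl ketone in water gives the achiral triketone and creates the future C10 quaternary carbon.

**Step 2**
Reactants: 3 2‑methyl‑2‑(3‑oxopentyl)cyclopentane‑1,3‑dione
Product: 4 (7aS)‑4,7a‑dimethyl‑2,3,7,7a‑tetrahydro‑1H‑indene‑1,5(6H)‑dione
Conditions: L‑phenylalanine (1.0 equiv), (1S)‑(+)‑camphor‑10‑sulfonic acid (0.5 equiv), DMF, 30→70 °C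
Reagents that add atoms: none
Why: Amino‑acid‑mediated enamine aldol cyclodehydration (Hajos–Parrish–Eder–Sauer–Wiechert reaction) differentiates the two enantiotopic ring carbonyls and sets the quaternary centre as 7aS (about 90% ee expected, upgraded by crystallisation).

**Step 3**
Reactants: 4 (7aS)‑4,7a‑dimethyl‑2,3,7,7a‑tetrahydro‑1H‑indene‑1,5(6H)‑dione
Product: 9 (4aR)‑1,4a‑dimethyl‑4,4a,7,8‑tetrahydronaphthalene‑2,6(3H,5H)‑dione, via potassium dienolate 5 (not isolated), via dibromomethyl alkoxide 6 (not isolated), via bromolithiomethyl carbenoid 7 (not isolated), via ring‑expanded bis‑enolate 8 (not isolated)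
Conditions: KH (1.0 equiv), THF, 0 °C→rt; CH2Br2, LiTMP (lithium 2,2,6,6‑tetramethylpiperidide), −78 °C; n‑BuLi, −95 °C→rt; 2 M HCl, rt
Reagents that add atoms: dibromomethane BrCBr
Why: Proposed new method: a one‑flask, enolate‑masked β‑oxido‑carbenoid ring enlargement in which KH first converts the enone into its thermodynamic extended potassium dienolate (switching off the C5 carbonyl toward organolithiums), dibromomethyllithium then adds only to the C1 ketone from the face opposite the angular methyl, bromine–lithium exchange gives the β‑oxido carbenoid, and its 1,2‑shift with loss of LiBr moves the more electron‑rich quaternary carbon C7a (with retention, so the stereocentre is carried over) onto the carbenoid carbon, inserting CH2 on the quaternary side before acidic work‑up protonates both enolates and reconjugates the enone; the closest known reaction type is the dibromomethyllithium/n‑BuLi ring enlargement of simple cycloalkanones (Taguchi–Yamamoto–Nozaki type), not yet shown on an enolate‑masked enedione or an α‑quaternary hydrindanone.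

**Step 4**
Reactants: 9 (4aR)‑1,4a‑dimethyl‑4,4a,7,8‑tetrahydronaphthalene‑2,6(3H,5H)‑dione
Product: 11 (4S,5R,10R)‑4‑hydroxy‑11,12,13‑trinoreudesmane‑3,8‑dione (4α‑OH, 4β‑Me, 5α‑H), via 4α‑hydroperoxide 10 (not isolated)
Conditions: Mn(dpm)3 (tris(dipivaloylmethanato)manganese, 10 mol%), PhSiH3, O2 (1 atm), iPrOH/CH2Cl2, 0 °C; then P(OEt)3
Reagents that add atoms: dioxygen O=O
Why: Metal‑hydride hydrogen‑atom transfer to the enone (Mukaiyama‑type reductive α‑hydroxylation) delivers H to C5 on the α face anti to the angular methyl (trans‑decalin), and O2 traps the C4 α‑keto radical on the same α face because the β face is blocked by the 1,3‑diaxial C10 methyl, giving the 4α‑hydroperoxide that the phosphite reduces.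

**Step 5**
Reactants: 11 (4S,5R,10R)‑4‑hydroxy‑11,12,13‑trinoreudesmane‑3,8‑dione
Product: 12 (3S,4S,5R,10R)‑3,4‑dihydroxy‑11,12,13‑trinoreudesman‑8‑one (3β,4α‑diol)
Conditions: Me4NBH(OAc)3, MeCN/AcOH (1:1), −20 °C→rt
Reagents that add atoms: none
Why: Hydroxyl‑directed triacetoxyborohydride reduction (Saksena–Evans type) binds the 4α‑OH and delivers hydride to C3 on the α face, which is also the intrinsically favoured axial trajectory, giving the equatorial 3β‑alcohol trans to the 4α‑OH while the undirected C8 ketone is untouched.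

**Step 6**
Reactants: 12 (3S,4S,5R,10R)‑3,4‑dihydroxy‑11,12,13‑trinoreudesman‑8‑one; 13 acetone
Product: 14 (3S,4S,5R,10R)‑3,4,11‑trihydroxyeudesman‑8‑one (mixture of C7 epimers)
Conditions: LiN(iPr)2 (3.3 equiv), THF, −78 °C; acetone, −78 °C; AcOH quench at −78 °C
Reagents that add atoms: none
Why: After both hydroxyls are deprotonated, kinetic enolisation of the C8 ketone goes toward C7 (away from the quaternary C10 side, as 2‑keto‑5α‑steroids enolise toward C3) and the lithium enolate undergoes directed aldol addition to acetone; the new C7 centre is uncontrolled and is erased in step 7.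

**Step 7**
Reactants: 14 (3S,4S,5R,10R)‑3,4,11‑trihydroxyeudesman‑8‑one
Product: 15 (3S,4S,5R,10R)‑3,4‑dihydroxyeudesm‑7(11)‑en‑8‑one
Conditions: TsOH·H2O (10 mol%), PhH, 40 °C
Reagents that add atoms: none
Why: Mild acid dehydrates the β‑hydroxy ketone through its enol (completing the aldol condensation) to the conjugated isopropylidene ketone, conditions under which the isolated tertiary C4‑OH next to the C3‑OH does not ionise.

**Step 8**
Reactants: 15 (3S,4S,5R,10R)‑3,4‑dihydroxyeudesm‑7(11)‑en‑8‑one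
Product: 17 (3S,4S,5R,10R)‑3,4,11‑trihydroxyeudesm‑6‑en‑8‑one, via 11‑hydroperoxide 16 (not isolated)
Conditions: O2, tetraphenylporphyrin (sensitiser), hν (white LED), CH2Cl2, 0 °C; then PPh3
Reagents that add atoms: dioxygen O=O
Why: Schenck ene reaction of singlet oxygen with the s‑cis alkylidene ketone abstracts the C6 hydrogen geminal to the carbonyl and puts oxygen on C11 (the pulegone to 8‑hydroperoxy‑p‑menth‑4‑en‑3‑one pattern), moving the double bond to C6=C7 without touching C5, and PPh3 reduces the hydroperoxide.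

**Step 9**
Reactants: 18 (E)‑2‑methylbut‑2‑en‑1‑ol (tiglyl alcohol)
Product: 19 (2R,3R)‑(2,3‑dimethyloxiran‑2‑yl)methanol
Conditions: Ti(OiPr)4 (10 mol%), D‑(−)‑diethyl tartrate (12 mol%), t‑BuOOH, 4 Å molecular sieves, CH2Cl2, −20 °C
Reagents that add atoms: tert‑butyl hydroperoxide CC(C)(C)OO
Why: Sharpless asymmetric epoxidation with the D‑(−)‑tartrate ligand delivers oxygen to the alkene face that gives the (2R,3R) epoxide, and the E geometry fixes the two methyls cis.

**Step 10**
Reactants: 19 (2R,3R)‑(2,3‑dimethyloxiran‑2‑yl)methanol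
Product: 20 (2S,3R)‑2,3‑dimethyloxirane‑2‑carboxylic acid
Conditions: RuCl3·xH2O (2 mol%), NaIO4, CCl4/MeCN/H2O, rt
Reagents that add atoms: water O
Why: RuO4 generated in situ oxidises the primary alcohol through the aldehyde hydrate to the acid without opening the epoxide, and the C2 descriptor changes from R to S only through the priority change.

**Step 11**
Reactants: 17 (3S,4S,5R,10R)‑3,4,11‑trihydroxyeudesm‑6‑en‑8‑one; 20 (2S,3R)‑2,3‑dimethyloxirane‑2‑carboxylic acid
Product: 22 CNP0272928.2 (3β‑[(2S,3R)‑2,3‑dimethyloxirane‑2‑carbonyloxy]‑4α,11‑dihydroxyeudesm‑6‑en‑8‑one), via mixed anhydride 21 (not isolated)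
Conditions: 2,4,6‑trichlorobenzoyl chloride, Et3N, THF, rt; then 17, DMAP, toluene, rt→40 °C
Reagents that add atoms: none
Why: Yamaguchi esterification acylates only the secondary equatorial C3‑OH, since the tertiary C4 and C11 hydroxyls are inert to the mixed anhydride, with retention at every stereocentre.

**Compound list**
1 | 2‑methylcyclopentane‑1,3‑dione | CC1C(=O)CCC1=O | starting material
2 | pent‑1‑en‑3‑one | CCC(=O)C=C | starting material
3 | 2‑methyl‑2‑(3‑oxopentyl)cyclopentane‑1,3‑dione | CCC(=O)CCC1(C)C(=O)CCC1=O | intermediate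
4 | (7aS)‑4,7a‑dimethyl‑2,3,7,7a‑tetrahydro‑1H‑indene‑1,5(6H)‑dione | O=C1CC[C@]2(C)C(=O)CCC2=C1C | intermediate
5 | potassium extended dienolate of 4 (O–C5=C4 and C3a=C3 double bonds, C1 ketone intact, 7aS) | [K+].[O-]C1=C(C)C2=CCC(=O)[C@@]2(C)CC1 | intermediate
6 | (1S,7aS)‑1‑(dibromomethyl) 1,5‑bis(olate) of the dienolate, K/Li salt (CHBr2 on the face opposite the angular methyl) | [K+].[Li+].[O-]C1=C(C)C2=CC[C@@]([O-])(C(Br)Br)[C@@]2(C)CC1 | intermediate
7 | 1‑[bromo(lithio)methyl] β‑oxido carbenoid derived from 6 (carbenoid carbon configurationally undefined) | [K+].[Li+].[O-]C1=C(C)C2=CC[C@@]([O-])(C([Li])Br)[C@@]2(C)CC1 | intermediate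
8 | ring‑expanded bis‑enolate (C8 enolate toward C9, ring A dienolate, 10R), K/Li salt | [K+].[Li+].[O-]C1=C(C)C2=CCC([O-])=C[C@@]2(C)CC1 | intermediate
9 | (4aR)‑1,4a‑dimethyl‑4,4a,7,8‑tetrahydronaphthalene‑2,6(3H,5H)‑dione (11,12,13‑trinoreudesm‑4‑ene‑3,8‑dione) | O=C1CC[C@]2(C)CC(=O)CCC2=C1C | intermediate
10 | (4S,5R,10R)‑4‑hydroperoxy‑11,12,13‑trinoreudesmane‑3,8‑dione | O=C1CC[C@]2(C)CC(=O)CC[C@H]2[C@]1(C)OO | intermediate
11 | (4S,5R,10R)‑4‑hydroxy‑11,12,13‑trinoreudesmane‑3,8‑dione | O=C1CC[C@]2(C)CC(=O)CC[C@H]2[C@]1(C)O | intermediate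
12 | (3S,4S,5R,10R)‑3,4‑dihydroxy‑11,12,13‑trinoreudesman‑8‑one | O[C@H]1CC[C@]2(C)CC(=O)CC[C@H]2[C@]1(C)O | intermediate
13 | acetone | CC(C)=O | starting material
14 | (3S,4S,5R,10R)‑3,4,11‑trihydroxyeudesman‑8‑one, C7 epimers | O[C@H]1CC[C@]2(C)CC(=O)C(C(C)(C)O)C[C@H]2[C@]1(C)O | intermediate
15 | (3S,4S,5R,10R)‑3,4‑dihydroxyeudesm‑7(11)‑en‑8‑one | O[C@H]1CC[C@]2(C)CC(=O)C(=C(C)C)C[C@H]2[C@]1(C)O | intermediate
16 | (3S,4S,5R,10R)‑11‑hydroperoxy‑3,4‑dihydroxyeudesm‑6‑en‑8‑one | O[C@H]1CC[C@]2(C)CC(=O)C(C(C)(C)OO)=C[C@H]2[C@]1(C)O | intermediate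
17 | (3S,4S,5R,10R)‑3,4,11‑trihydroxyeudesm‑6‑en‑8‑one | O[C@H]1CC[C@]2(C)CC(=O)C(C(C)(C)O)=C[C@H]2[C@]1(C)O | intermediate
18 | (E)‑2‑methylbut‑2‑en‑1‑ol | C/C=C(\C)CO | starting material
19 | (2R,3R)‑(2,3‑dimethyloxiran‑2‑yl)methanol | C[C@H]1O[C@]1(C)CO | intermediate
20 | (2S,3R)‑2,3‑dimethyloxirane‑2‑carboxylic acid | C[C@H]1O[C@]1(C)C(=O)O | intermediate
21 | (2S,3R)‑2,3‑dimethyloxirane‑2‑carboxylic 2,4,6‑trichlorobenzoic anhydride | C[C@H]1O[C@]1(C)C(=O)OC(=O)c1c(Cl)cc(Cl)cc1Cl | intermediate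
22 | CNP0272928.2, 3β‑[(2S,3R)‑2,3‑dimethyloxirane‑2‑carbonyloxy]‑4α,11‑dihydroxyeudesm‑6‑en‑8‑one (3S,4S,5R,10R) | C[C@H]1O[C@]1(C)C(=O)O[C@H]1CC[C@]2(C)CC(=O)C(C(C)(C)O)=C[C@H]2[C@]1(C)O | target

**Step count and risks**
Total: 11 steps. Longest linear sequence: 9 steps (steps 1–8 and 11); the acid branch is steps 9–10.

Step 3 (the proposed new ring expansion) is the most likely to fail. The polyanionic sequence may stall at addition to the hindered C1 ketone, or the CH2 carbon may migrate instead of the quaternary one. Fallback with known chemistry: from 4, thioketalisation of the enone carbonyl with propane‑1,3‑dithiol and BF3·OEt2 (selective for the conjugated carbonyl, double bond staying at C3a=C4) gives the C5 1,3‑dithiane of 4 F1. The classical two‑stage dibromomethyllithium addition and n‑BuLi‑induced rearrangement on its only free carbonyl gives the ring‑expanded dithiane ketone F2. Oxidative dethioketalisation with PhI(O2CCF3)2 in aqueous MeCN then returns to 9.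

Step 4 is the second risk. Hydrogen‑atom transfer to a tetrasubstituted enone can be slow, and the 5α/5β ratio is not guaranteed. Fallback: from 9, selective ketalisation of the saturated C8 ketone (ethylene glycol, TsOH) gives the 8,8‑ethylenedioxy enone F3. Li/NH3 reduction with trapping of the regiospecific enolate by TMSCl gives the trans‑fused C3 trimethylsilyl enol ether F4. Rubottom oxidation (mCPBA, NaHCO3) on the α face gives the 4α‑trimethylsilyloxy 3‑ketone ketal F5, and aqueous HCl removes the silyl group and the ketal to rejoin the route at 11.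

Step 8 is the third risk. Singlet oxygen reacts slowly with enones and may abstract a methyl hydrogen of the isopropylidene group instead of H‑6. Fallback: from 14 (before dehydration), Yamaguchi esterification with 20 through 21 gives the 3‑O‑[(2S,3R)‑2,3‑dimethyloxirane‑2‑carbonyl] 4,11‑dihydroxy‑8‑ketone F6. IBX in DMSO at 70 °C then dehydrogenates it to the enone; only C6–C7 can be desaturated because C10 is quaternary, so this arrives directly at 22.

**Further compounds**
F1 | step 3 | C5 1,3‑dithiane of 4 (7aS) | C13(SCCCS3)CC[C@]2(C)C(=O)CCC2=C1C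
F2 | step 3 | C3 1,3‑dithiane of 9 (10R, eudesmane numbering) | C13(SCCCS3)CC[C@]2(C)CC(=O)CCC2=C1C
F3 | step 4 | 8,8‑ethylenedioxy‑11,12,13‑trinoreudesm‑4‑en‑3‑one (10R) | O=C1CC[C@]2(C)CC3(OCCO3)CCC2=C1C
F4 | step 4 | 3‑trimethylsilyloxy‑8,8‑ethylenedioxy‑11,12,13‑trinor‑5α‑eudesm‑3‑ene | C[Si](C)(C)OC=1CC[C@]2(C)CC3(OCCO3)CC[C@H]2C=1C
F5 | step 4 | 4α‑trimethylsilyloxy‑8,8‑ethylenedioxy‑11,12,13‑trinor‑5α‑eudesman‑3‑one | O=C1CC[C@]2(C)CC3(OCCO3)CC[C@H]2[C@]1(C)O[Si](C)(C)C
F6 | step 8 | 3β‑[(2S,3R)‑2,3‑dimethyloxirane‑2‑carbonyloxy]‑4α,11‑dihydroxyeudesman‑8‑one, C7 epimers | C[C@H]1O[C@]1(C)C(=O)O[C@H]1CC[C@]2(C)CC(=O)C(C(C)(C)O)C[C@H]2[C@]1(C)O
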